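The quinone ring, numbered C1 (C=O), C2 (OH), C3 (chain), C4 (C=O), C5 (OH), C6 (H), is disconnected at C5–C6, the bond between its only CH and an oxygenated neighbour. That bond is made by thermal ring expansion of a squarate-derived 4-(1-ethoxyvinyl)cyclobutenone: 4π opening gives a dienylketene whose ketene carbon (C5) closes by 6π electrocyclisation onto the vinyl CH2 (C6), assembling the tetraoxygenated, alkylated benzene ring in one operation. The step exploits C6 being the lone unsubstituted ring atom, para to alkylated C3, so C2 to C5 map onto the four squarate carbons and C1 and C6 onto ethyl vinyl ether. Oxidation and ether hydrolysis follow.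

Key step: step 6

Remark: the two tautomers of a 2,5-dihydroxy-1,4-benzoquinone with this substitution pattern are the same compound, so it is immaterial which pair of ring oxygens is carried as ethers; the cyclobutene intermediates are racemic (13 a diastereomer mixture), the target being achiral.

Step 1
Reactants: 1 (E)-dec-5-en-1-ol
Product: 2 (E)-1-bromodec-5-ene
Conditions: CBr4, PPh3, CH2Cl2, 0 °C to rt
Reagents that add atoms: carbon tetrabromide, BrC(Br)(Br)Br
Why: Appel reaction, in which bromide displaces the primary alkoxyphosphonium group by SN2 under neutral conditions that leave the E-alkene untouched.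

Step 2
Reactants: 2 (E)-1-bromodec-5-ene; 3 1,9-dibromononane
Product: 5 (E)-1-bromononadec-14-ene, via (E)-dec-5-enylmagnesium bromide 4 (not isolated)
Conditions: Mg, THF, rt; then added to 3 (3 equiv), Li2CuCl4 (3 mol %), THF, −10 to 0 °C
Reagents that add atoms: none
Why: Copper-catalysed sp3–sp3 cross-coupling of a primary alkyl Grignard reagent with a primary alkyl bromide, in which the excess of dibromide should hold the reaction at mono-substitution and the alkene geometry is not involved.

Step 3
Reactants: 5 (E)-1-bromononadec-14-ene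
Product: 6 (E)-1-iodononadec-14-ene
Conditions: NaI, acetone, reflux
Reagents that add atoms: sodium iodide, [Na+].[I-]
Why: Finkelstein reaction, an SN2 halide exchange driven by precipitation of NaBr, which should provide the iodide needed for a clean iodine–lithium exchange.

Step 4
Reactants: 7 ethyl vinyl ether; 8 dimethyl squarate (3,4-dimethoxycyclobut-3-ene-1,2-dione)
Product: 11 racemic 4-(1-ethoxyvinyl)-2,3,4-trimethoxycyclobut-2-en-1-one, via 1-ethoxyvinyllithium 9 (not isolated), via lithium alkoxide 10 (not isolated)
Conditions: 7 (excess), t-BuLi, THF, −78 to 0 °C; then added to 8, THF, −78 °C; then MeOTf, −78 to 0 °C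
Reagents that add atoms: methyl trifluoromethanesulfonate, COS(=O)(=O)C(F)(F)F
Why: α-Lithiation of the enol ether gives an acyl-anion equivalent that adds 1,2 to one squarate carbonyl (the remaining carbonyl of the adduct is a deactivated vinylogous ester), and the alkoxide is O-methylated in the flask by a Williamson-type etherification; the new quaternary centre is racemic and is destroyed in step 6.

Step 5
Reactants: 6 (E)-1-iodononadec-14-ene; 11 racemic 4-(1-ethoxyvinyl)-2,3,4-trimethoxycyclobut-2-en-1-one
Product: 14 racemic 4-(1-ethoxyvinyl)-2,4-dimethoxy-3-[(E)-nonadec-14-enyl]cyclobut-2-en-1-one, via (E)-nonadec-14-enyllithium 12 (not isolated), via tertiary lithium alkoxide 13 (not isolated)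
Conditions: 6, t-BuLi (2 equiv), Et2O, −78 °C; then 11, THF, −78 °C; then (CF3CO)2O, −78 °C; aq. NaHCO3 quench at −78 °C
Reagents that add atoms: water, O
Why: Iodine–lithium exchange and 1,2-addition to the vinylogous-ester carbonyl, followed by trifluoroacetylation and ionisation of the tertiary alkoxide, should give a methoxy-stabilised cyclobutenyl cation that is hydrolysed on work-up, a net 1,3-carbonyl transposition that places the chain on the ring carbon next to the quaternary centre.

Step 6
Reactants: 14 racemic 4-(1-ethoxyvinyl)-2,4-dimethoxy-3-[(E)-nonadec-14-enyl]cyclobut-2-en-1-one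
Product: 17 5-ethoxy-2,4-dimethoxy-3-[(E)-nonadec-14-enyl]phenol, via dienylketene 15 (not isolated), via cyclohexa-2,4-dienone 16 (not isolated)
Conditions: PhMe (0.02 M, degassed), 110 °C
Reagents that add atoms: none
Why: Heating should open the strained cyclobutenone by a conrotatory 4π-electrocyclic ring opening to dienylketene 15, and a thermal disrotatory 6π-electrocyclisation then joins the electrophilic ketene carbon to the terminal CH2 of the electron-rich 1-ethoxyvinyl group to give cyclohexa-2,4-dienone 16, which aromatises by enolisation to phenol 17. The closest known reaction type is the thermal ring expansion of 4-alkenyl-4-alkoxy- or 4-hydroxycyclobutenones to hydroquinone derivatives, the alkenyl counterpart of the Moore rearrangement. The six-membered carbocycle is closed by the 6π-electrocyclisation, the new bond lying between the future ring CH and the carbon that becomes the phenolic C–OH. No stereocentre remains, because the quaternary centre of 14 becomes sp2 on ring opening and the CH2 of 16 loses a hydrogen on aromatisation. The step needs torquoselectivity, which the donor methoxy group on the sp3 carbon secures by rotating outward and so turning the vinyl group inward, cis to the ketene; the substitution pattern is fixed by the constitution of 14 and the remote E-alkene should be inert at this temperature.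

Step 7
Reactants: 17 5-ethoxy-2,4-dimethoxy-3-[(E)-nonadec-14-enyl]phenol
Product: 18 5-ethoxy-2-methoxy-3-[(E)-nonadec-14-enyl]-1,4-benzoquinone
Conditions: (NH4)2Ce(NO3)6, MeCN–H2O, 0 °C
Reagents that add atoms: water, O
Why: Oxidative demethylation of a para-methoxyphenol, in which two one-electron oxidations by tetravalent cerium give an oxocarbenium ion that water captures at the methoxy-bearing carbon, and loss of methanol leaves the para-quinone without touching the isolated alkene.

Step 8
Reactants: 18 5-ethoxy-2-methoxy-3-[(E)-nonadec-14-enyl]-1,4-benzoquinone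
Product: 20 2,5-dihydroxy-3-[(E)-nonadec-14-enyl]-1,4-benzoquinone, via disodium quinonediolate 19 (not isolated)
Conditions: 2 M aq. NaOH, EtOH, Ar, 60 °C; then 2 M HCl, 0 °C
Reagents that add atoms: sodium hydroxide, [Na+].[OH-]
Why: Both alkoxy groups are vinylogous esters of the quinone and should be replaced by hydroxide through conjugate addition–elimination (vinylogous saponification), and acidification of the dianion gives the dihydroxyquinone.

Compound list
1 | (E)-dec-5-en-1-ol | CCCC/C=C/CCCCO | starting material
2 | (E)-1-bromodec-5-ene | CCCC/C=C/CCCCBr | intermediate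
3 | 1,9-dibromononane | BrCCCCCCCCCBr | starting material
4 | (E)-dec-5-enylmagnesium bromide | CCCC/C=C/CCCC[Mg]Br | intermediate
5 | (E)-1-bromononadec-14-ene | CCCC/C=C/CCCCCCCCCCCCCBr | intermediate
6 | (E)-1-iodononadec-14-ene | CCCC/C=C/CCCCCCCCCCCCCI | intermediate
7 | ethyl vinyl ether | C=COCC | starting material
8 | dimethyl squarate (3,4-dimethoxycyclobut-3-ene-1,2-dione) | COC1=C(OC)C(=O)C1=O | starting material
9 | 1-ethoxyvinyllithium | [Li]C(=C)OCC | intermediate
10 | lithium 1-(1-ethoxyvinyl)-2,3-dimethoxy-4-oxocyclobut-2-en-1-olate (racemic) | [Li]OC1(C(=C)OCC)C(OC)=C(OC)C1=O | intermediate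
11 | 4-(1-ethoxyvinyl)-2,3,4-trimethoxycyclobut-2-en-1-one (racemic) | COC1(C(=C)OCC)C(OC)=C(OC)C1=O | intermediate
12 | (E)-nonadec-14-enyllithium | CCCC/C=C/CCCCCCCCCCCCC[Li] | intermediate
13 | lithium 4-(1-ethoxyvinyl)-2,3,4-trimethoxy-1-[(E)-nonadec-14-enyl]cyclobut-2-en-1-olate (diastereomer mixture) | CCCC/C=C/CCCCCCCCCCCCCC1(O[Li])C(OC)=C(OC)C1(OC)C(=C)OCC | intermediate
14 | 4-(1-ethoxyvinyl)-2,4-dimethoxy-3-[(E)-nonadec-14-enyl]cyclobut-2-en-1-one (racemic) | CCCC/C=C/CCCCCCCCCCCCCC1=C(OC)C(=O)C1(OC)C(=C)OCC | intermediate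
15 | (3E)-5-ethoxy-2,4-dimethoxy-3-[(E)-nonadec-14-enyl]hexa-1,3,5-trien-1-one (dienylketene, ethoxyvinyl group cis to the ketene) | CCCC/C=C/CCCCCCCCCCCCC/C(=C(\OC)C(=C)OCC)C(OC)=C=O | intermediate
16 | 5-ethoxy-2,4-dimethoxy-3-[(E)-nonadec-14-enyl]cyclohexa-2,4-dien-1-one | CCCC/C=C/CCCCCCCCCCCCCC1=C(OC)C(=O)CC(OCC)=C1OC | intermediate
17 | 5-ethoxy-2,4-dimethoxy-3-[(E)-nonadec-14-enyl]phenol | CCCC/C=C/CCCCCCCCCCCCCc1c(OC)c(O)cc(OCC)c1OC | intermediate
18 | 5-ethoxy-2-methoxy-3-[(E)-nonadec-14-enyl]-1,4-benzoquinone | CCCC/C=C/CCCCCCCCCCCCCC1=C(OC)C(=O)C=C(OCC)C1=O | intermediate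
19 | disodium 3-[(E)-nonadec-14-enyl]-1,4-benzoquinone-2,5-diolate | CCCC/C=C/CCCCCCCCCCCCCC1=C([O-])C(=O)C=C([O-])C1=O.[Na+].[Na+] | intermediate
20 | 2,5-dihydroxy-3-[(E)-nonadec-14-enyl]-1,4-benzoquinone | CCCC/C=C/CCCCCCCCCCCCCC1=C(O)C(=O)C=C(O)C1=O | target

Total step count: 8. Longest linear sequence: 7 (steps 1, 2, 3, 5, 6, 7, 8); step 4 is the convergent branch.

Steps most likely to fail

1. Step 5. What may go wrong: acid released during the anhydride-induced ionisation hydrolyses the 1-ethoxyvinyl enol ether, or the cyclobutenyl cation is quenched by migration of the electron-rich vinyl group instead of by water. The fallback sets out from 8 and 12 and comes back at 19. It carries an acid-stable plain vinyl group through the transposition and the ring expansion (the ring is still closed at the same bond by the same electrocyclic cascade) and brings in the fourth oxygen afterwards through an amine. Vinylmagnesium bromide is added to 8 (THF, −78 °C) and the alkoxide trapped with MeOTf to give 2,3,4-trimethoxy-4-vinylcyclobut-2-en-1-one F1. Addition of 12 and treatment with (CF3CO)2O as in step 5 should give 2,4-dimethoxy-3-[(E)-nonadec-14-enyl]-4-vinylcyclobut-2-en-1-one F2. Thermolysis in toluene at 110 °C should give 2,4-dimethoxy-3-[(E)-nonadec-14-enyl]phenol F3, and oxidation with (NH4)2Ce(NO3)6 should give 2-methoxy-3-[(E)-nonadec-14-enyl]-1,4-benzoquinone F4. Conjugate addition of dimethylamine in ethanol under air should give 5-(dimethylamino)-2-methoxy-3-[(E)-nonadec-14-enyl]-1,4-benzoquinone F5; the methoxy group deactivates the carbonyl vinylogous to it, so the amine should enter at C5, para to the methoxy-bearing carbon. Hot aqueous NaOH in ethanol should then displace both the methoxy and the dimethylamino group and rejoin the route at 19.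

2. Step 4. What may go wrong: O-methylation of the hindered tertiary lithium alkoxide is slow, so that on warming the addition reverses or a second equivalent of 9 adds, and the triflate alkylates the enol ether instead. The fallback sets out from 10 and comes back at 18. The alkoxide is capped as a silyl ether, which forms at −78 °C, and the silyl group is carried as far as the oxidation. Me3SiCl is added to 10 to give 4-(1-ethoxyvinyl)-2,3-dimethoxy-4-(trimethylsilyloxy)cyclobut-2-en-1-one F6. Addition of 12 and treatment with (CF3CO)2O should give 4-(1-ethoxyvinyl)-2-methoxy-3-[(E)-nonadec-14-enyl]-4-(trimethylsilyloxy)cyclobut-2-en-1-one F7. Thermolysis should give 5-ethoxy-2-methoxy-3-[(E)-nonadec-14-enyl]-4-(trimethylsilyloxy)phenol F8, which (NH4)2Ce(NO3)6 in aqueous MeCN should desilylate and oxidise to 18.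

3. Step 2. What may go wrong: double substitution of the dibromide, and radical 5-exo cyclisation during magnesium insertion into the hex-5-enyl-type bromide, give hydrocarbon by-products that are hard to separate. The fallback sets out from 2 and comes back at 6. The polarity is reversed, with 2 as the electrophile and a monofunctional C9 Grignard reagent. Commercial 9-bromononan-1-ol F9 is protected (3,4-dihydro-2H-pyran, PPTS) as 2-(9-bromononyloxy)tetrahydro-2H-pyran F10 and converted with Mg into 9-(tetrahydro-2H-pyran-2-yloxy)nonylmagnesium bromide F11. Coupling of F11 with 2 under Li2CuCl4 catalysis should give 2-[(E)-nonadec-14-enyloxy]tetrahydro-2H-pyran F12. Methanolysis (PPTS, MeOH) should give (E)-nonadec-14-en-1-ol F13, and I2, PPh3 and imidazole should convert it into 6.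

Further compounds
F1 | step 5 | 2,3,4-trimethoxy-4-vinylcyclobut-2-en-1-one | COC1(C=C)C(OC)=C(OC)C1=O
F2 | step 5 | 2,4-dimethoxy-3-[(E)-nonadec-14-enyl]-4-vinylcyclobut-2-en-1-one | CCCC/C=C/CCCCCCCCCCCCCC1=C(OC)C(=O)C1(OC)C=C
F3 | step 5 | 2,4-dimethoxy-3-[(E)-nonadec-14-enyl]phenol | CCCC/C=C/CCCCCCCCCCCCCc1c(OC)c(O)ccc1OC
F4 | step 5 | 2-methoxy-3-[(E)-nonadec-14-enyl]-1,4-benzoquinone | CCCC/C=C/CCCCCCCCCCCCCC1=C(OC)C(=O)C=CC1=O
F5 | step 5 | 5-(dimethylamino)-2-methoxy-3-[(E)-nonadec-14-enyl]-1,4-benzoquinone | CCCC/C=C/CCCCCCCCCCCCCC1=C(OC)C(=O)C=C(N(C)C)C1=O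
F6 | step 4 | 4-(1-ethoxyvinyl)-2,3-dimethoxy-4-(trimethylsilyloxy)cyclobut-2-en-1-one | C[Si](C)(C)OC1(C(=C)OCC)C(OC)=C(OC)C1=O
F7 | step 4 | 4-(1-ethoxyvinyl)-2-methoxy-3-[(E)-nonadec-14-enyl]-4-(trimethylsilyloxy)cyclobut-2-en-1-one | CCCC/C=C/CCCCCCCCCCCCCC1=C(OC)C(=O)C1(O[Si](C)(C)C)C(=C)OCC
F8 | step 4 | 5-ethoxy-2-methoxy-3-[(E)-nonadec-14-enyl]-4-(trimethylsilyloxy)phenol | CCCC/C=C/CCCCCCCCCCCCCc1c(OC)c(O)cc(OCC)c1O[Si](C)(C)C
F9 | step 2 | 9-bromononan-1-ol | OCCCCCCCCCBr
F10 | step 2 | 2-(9-bromononyloxy)tetrahydro-2H-pyran | BrCCCCCCCCCOC1CCCCO1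
F11 | step 2 | 9-(tetrahydro-2H-pyran-2-yloxy)nonylmagnesium bromide | Br[Mg]CCCCCCCCCOC1CCCCO1
F12 | step 2 | 2-[(E)-nonadec-14-enyloxy]tetrahydro-2H-pyran | CCCC/C=C/CCCCCCCCCCCCCOC1CCCCO1
F13 | step 2 | (E)-nonadec-14-en-1-ol | CCCC/C=C/CCCCCCCCCCCCCO
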